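**Retrosynthetic overview**
1. Target 24 ⇐ nonabenzyl ether 23 (global debenzylation) ⇐ Heck union of 4-vinylbenzofuran 12 with the bis(dihydrobenzofuran) bromide 22; the E-stilbene bond is made last.
2. The C2–C3 bond of each furan ring ⇐ acyl anion (Breslow intermediate) of 4-(benzyloxy)benzaldehyde 8 + an ortho-quinone methide, giving an o-hydroxy α,α-diaryl ketone that carries the future C3 stereocentre.
3. One ketone (10) serves twice: acid dehydration gives the benzofuran (first ring), reduction/acid etherification gives the outer trans-dihydrobenzofuran (second ring).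
4. The central trans-dihydrobenzofuran (third ring) comes from a second acyl-anion/quinone-methide addition with the antipodal carbene catalyst, on a sulfone built from the aryllithium of 14 and 5-bromosalicylaldehyde 15.
5. Both quinone-methide precursors are sulfones from salicylaldehyde + aryl-metal additions; the skeleton comes from 1, 8 and 15 plus a vinyl boronate.

Assumption: 1 is bought as such, and the facial sense of the triazolium catalyst is assigned by analogy ((5aS,10bR) → (S)-10); both antipodes are commercial, so if the sense is the reverse the two antipodes are exchanged between steps 4 and 9.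

**Step 1**
Reactants: 1 1,3-bis(benzyloxy)-5-bromobenzene
Product: 3 2,4-bis(benzyloxy)-6-bromobenzaldehyde, via iminium chloride 2 (not isolated)
Conditions: POCl3 (3 equiv), DMF, 90 °C; then H2O, 60 °C
Reagents that add atoms: N,N-dimethylformamide CN(C)C=O; water O
Why: Vilsmeier–Haack formylation goes para to one benzyloxy group and ortho to the other, at the position next to Br and not the more hindered one between the two benzyloxy groups, as the dimethyl analogue does.

**Step 2**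
Reactants: 3 2,4-bis(benzyloxy)-6-bromobenzaldehyde
Product: 4 4-(benzyloxy)-2-bromo-6-hydroxybenzaldehyde
Conditions: MgBr2·OEt2 (2.5 equiv), toluene/Et2O, 80 °C; 1 M HCl work-up
Reagents that add atoms: none
Why: Chelation-controlled selective debenzylation: magnesium bridges the aldehyde oxygen and the ortho ether oxygen, so bromide cleaves only that benzyl group and the para ether stays.

**Step 3**
Reactants: 4 4-(benzyloxy)-2-bromo-6-hydroxybenzaldehyde; 1 1,3-bis(benzyloxy)-5-bromobenzene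
Product: 7 5-(benzyloxy)-2-{[3,5-bis(benzyloxy)phenyl](4-methylbenzenesulfonyl)methyl}-3-bromophenol (racemic), via Grignard reagent 5 (not isolated), via benzhydrol 6 (not isolated)
Conditions: 1 (2.3 equiv), Mg, THF, 50 °C; add 4, 0 °C → rt; H2O quench, extract; crude 6, TolSO2Na (2 equiv), HCO2H/H2O/CH2Cl2, rt
Reagents that add atoms: sodium 4-methylbenzenesulfinate Cc1ccc(cc1)S(=O)[O-].[Na+]
Why: Grignard 1,2-addition (one equivalent is spent on the phenol) followed by acid-promoted SN1 substitution of the ortho-hydroxy/para-alkoxy-activated benzhydrol by sulfinic acid gives a bench-stable quinone-methide precursor.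

**Step 4**
Reactants: 7 the sulfone from step 3; 8 4-(benzyloxy)benzaldehyde
Product: 10 (2S)-2-[4-(benzyloxy)-2-bromo-6-hydroxyphenyl]-1-[4-(benzyloxy)phenyl]-2-[3,5-bis(benzyloxy)phenyl]ethan-1-one, via ortho-quinone methide 9 (not isolated)
Conditions: (5aS,10bR)-2-(pentafluorophenyl)-5a,10b-dihydro-4H,6H-indeno[2,1-b][1,2,4]triazolo[4,3-d][1,4]oxazin-2-ium tetrafluoroborate (15 mol%), Cs2CO3 (1.3 equiv), 8 (2 equiv), 4 Å MS, CH2Cl2, −20 → 0 °C; pH 7 buffer work-up
Reagents that add atoms: none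
Why: Proposed new method: carbonate expels sulfinate from 7 to release quinone methide 9 while the triazolylidene turns 8 into its Breslow intermediate (acyl anion equivalent), which attacks the electrophilic exocyclic carbon in an aromatisation-driven 1,4-addition (Stetter-type), the aminoindanol backbone shielding one face so that the new centre is S and the product phenoxide/hemiketal resisting enolisation; the closest known reactions are the racemic azolium-catalysed nucleophilic acylation of ortho-quinone methides and enantioselective intermolecular Stetter reactions.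

**Step 5**
Reactants: 10 the (S)-ketone
Product: 11 6-(benzyloxy)-2-[4-(benzyloxy)phenyl]-3-[3,5-bis(benzyloxy)phenyl]-4-bromo-1-benzofuran
Conditions: TsOH·H2O (10 mol%), toluene, 60 °C
Reagents that add atoms: none
Why: Acid-catalysed cyclodehydration (phenol onto ketone, hemiketal, loss of water) gives the aromatic benzofuran; the stereocentre is deliberately erased here.

**Step 6**
Reactants: 11 the 4-bromobenzofuran
Product: 12 6-(benzyloxy)-2-[4-(benzyloxy)phenyl]-3-[3,5-bis(benzyloxy)phenyl]-4-ethenyl-1-benzofuran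
Conditions: CH2=CH–Bpin (1.5 equiv), PdCl2(dppf) (5 mol%), K2CO3, 1,4-dioxane/H2O, 90 °C
Reagents that add atoms: 2-ethenyl-4,4,5,5-tetramethyl-1,3,2-dioxaborolane C=CB1OC(C)(C)C(C)(C)O1
Why: Suzuki–Miyaura vinylation tolerates the one ortho substituent on the aryl bromide and benzyl ethers are inert to it.

**Step 7**
Reactants: 10 the (S)-ketone
Product: 14 (2S,3S)-6-(benzyloxy)-2-[4-(benzyloxy)phenyl]-3-[3,5-bis(benzyloxy)phenyl]-4-bromo-2,3-dihydro-1-benzofuran, via diol 13 (not isolated)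
Conditions: NaBH4, CeCl3·7H2O, MeOH/THF, −40 → 0 °C; work-up; then TsOH·H2O (10 mol%), CH2Cl2, 0 °C
Reagents that add atoms: none
Why: Luche reduction is non-basic, so the α-centre is kept; acid then ionises the 4-benzyloxybenzylic alcohol and the ortho phenol traps the cation (SN1 cycloetherification), placing the 2-aryl group trans to the fixed 3-aryl group to give 2S,3S.

**Step 8**
Reactants: 14 the (2S,3S)-bromide; 15 5-bromo-2-hydroxybenzaldehyde
Product: 18 4-bromo-2-{[(2S,3S)-6-(benzyloxy)-2-[4-(benzyloxy)phenyl]-3-[3,5-bis(benzyloxy)phenyl]-2,3-dihydro-1-benzofuran-4-yl](4-methylbenzenesulfonyl)methyl}phenol (both epimers at the sulfonyl carbon), via aryllithium 16 (not isolated), via benzhydrol 17 (not isolated)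
Conditions: 14, n-BuLi (1.05 equiv), THF, −78 °C; add sodium salt of 15 (15, NaH, THF, 0 °C), −78 → −30 °C; H2O quench, extract; crude 17, TolSO2Na (2 equiv), HCO2H, CH2Cl2/H2O, rt
Reagents that add atoms: sodium 4-methylbenzenesulfinate Cc1ccc(cc1)S(=O)[O-].[Na+]
Why: Bromine–lithium exchange at −78 °C is faster than any benzylic deprotonation and the aryllithium adds to the aldehyde of the pre-formed phenoxide faster than it exchanges with its aryl bromide; sulfination then proceeds as in step 3 and the carbinol configuration is irrelevant.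

**Step 9**
Reactants: 18 the sulfone from step 8; 8 4-(benzyloxy)benzaldehyde
Product: 20 (2R)-2-(5-bromo-2-hydroxyphenyl)-1-[4-(benzyloxy)phenyl]-2-[(2S,3S)-6-(benzyloxy)-2-[4-(benzyloxy)phenyl]-3-[3,5-bis(benzyloxy)phenyl]-2,3-dihydro-1-benzofuran-4-yl]ethan-1-one, via ortho-quinone methide 19 (not isolated)
Conditions: (5aR,10bS)-2-(pentafluorophenyl)-5a,10b-dihydro-4H,6H-indeno[2,1-b][1,2,4]triazolo[4,3-d][1,4]oxazin-2-ium tetrafluoroborate (20 mol%), Cs2CO3 (1.3 equiv), 8 (2 equiv), 4 Å MS, CH2Cl2, −20 → 0 °C; pH 7 buffer work-up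
Reagents that add atoms: none
Why: Proposed new method: the same Breslow-intermediate 1,4-addition to an in situ ortho-quinone methide as in step 4, now with the antipodal triazolium so that catalyst control sets the new centre R against the remote 2S,3S unit, the wrong-face product being a separable diastereomer (which also removes any minor enantiomer carried from step 4); the closest known reactions are again racemic acylation of ortho-quinone methides and asymmetric intermolecular Stetter reactions.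

**Step 10**
Reactants: 20 the (2R)-ketone
Product: 22 (2R,3R)-5-bromo-2-[4-(benzyloxy)phenyl]-3-[(2S,3S)-6-(benzyloxy)-2-[4-(benzyloxy)phenyl]-3-[3,5-bis(benzyloxy)phenyl]-2,3-dihydro-1-benzofuran-4-yl]-2,3-dihydro-1-benzofuran, via diol 21 (not isolated)
Conditions: NaBH4, CeCl3·7H2O, MeOH/THF, −40 → 0 °C; work-up; then TsOH·H2O (10 mol%), CH2Cl2, 0 °C
Reagents that add atoms: none
Why: Luche reduction then SN1 cycloetherification as in step 7; the cation is trapped by the only ortho phenol and the new 2-aryl group ends trans to the 3-substituent, giving 2R,3R without touching the existing ring.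

**Step 11**
Reactants: 22 the bis(dihydrobenzofuran) bromide; 12 the 4-vinylbenzofuran
Product: 23 nonabenzyl ether of the target: (E)-1-{6-(benzyloxy)-2-[4-(benzyloxy)phenyl]-3-[3,5-bis(benzyloxy)phenyl]-1-benzofuran-4-yl}-2-{(2R,3R)-2-[4-(benzyloxy)phenyl]-3-[(2S,3S)-6-(benzyloxy)-2-[4-(benzyloxy)phenyl]-3-[3,5-bis(benzyloxy)phenyl]-2,3-dihydro-1-benzofuran-4-yl]-2,3-dihydro-1-benzofuran-5-yl}ethene
Conditions: Pd(OAc)2 (5 mol%), P(t-Bu)3·HBF4 (10 mol%), Cy2NMe (1.5 equiv), 1,4-dioxane, 90 °C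
Reagents that add atoms: none
Why: Mizoroki–Heck reaction: zerovalent palladium with the bulky electron-rich phosphine inserts into the electron-rich aryl bromide, and syn-insertion/syn-β-hydride elimination at the terminal alkene carbon gives the E-stilbene; no stereocentre is involved.

**Step 12**
Reactants: 23 the nonabenzyl ether
Product: 24 target CNP0135983.1
Conditions: BCl3 (20 equiv), pentamethylbenzene (30 equiv), CH2Cl2, −78 °C; MeOH/H2O quench at −78 °C
Reagents that add atoms: none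
Why: Lewis-acid debenzylation with a non-Lewis-basic cation scavenger cleaves the nine aryl benzyl ethers at −78 °C without reduction, leaving the stilbene, the benzofuran and the dihydrobenzofuran C–O bonds, and the scavenger prevents C-benzylation of the polyphenol.

**Compound list**
1 | 1,3-bis(benzyloxy)-5-bromobenzene | Brc1cc(OCc2ccccc2)cc(OCc2ccccc2)c1 | starting material
2 | N-{[2,4-bis(benzyloxy)-6-bromophenyl]methylidene}-N-methylmethanaminium chloride | C[N+](C)=Cc1c(OCc2ccccc2)cc(OCc2ccccc2)cc1Br.[Cl-] | intermediate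
3 | 2,4-bis(benzyloxy)-6-bromobenzaldehyde | O=Cc1c(OCc2ccccc2)cc(OCc2ccccc2)cc1Br | intermediate
4 | 4-(benzyloxy)-2-bromo-6-hydroxybenzaldehyde | O=Cc1c(O)cc(OCc2ccccc2)cc1Br | intermediate
5 | [3,5-bis(benzyloxy)phenyl]magnesium bromide | Br[Mg]c1cc(OCc2ccccc2)cc(OCc2ccccc2)c1 | intermediate
6 | [4-(benzyloxy)-2-bromo-6-hydroxyphenyl][3,5-bis(benzyloxy)phenyl]methanol (racemic) | OC(c1cc(OCc2ccccc2)cc(OCc2ccccc2)c1)c1c(O)cc(OCc2ccccc2)cc1Br | intermediate
7 | 5-(benzyloxy)-2-{[3,5-bis(benzyloxy)phenyl](4-methylbenzenesulfonyl)methyl}-3-bromophenol (racemic) | Cc1ccc(cc1)S(=O)(=O)C(c1cc(OCc2ccccc2)cc(OCc2ccccc2)c1)c1c(O)cc(OCc2ccccc2)cc1Br | intermediate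
8 | 4-(benzyloxy)benzaldehyde | O=Cc1ccc(OCc2ccccc2)cc1 | starting material
9 | 3-(benzyloxy)-6-{[3,5-bis(benzyloxy)phenyl]methylidene}-5-bromocyclohexa-2,4-dien-1-one | O=C1C=C(OCc2ccccc2)C=C(Br)C1=Cc1cc(OCc2ccccc2)cc(OCc2ccccc2)c1 | intermediate
10 | (2S)-2-[4-(benzyloxy)-2-bromo-6-hydroxyphenyl]-1-[4-(benzyloxy)phenyl]-2-[3,5-bis(benzyloxy)phenyl]ethan-1-one | O=C(c1ccc(OCc2ccccc2)cc1)[C@@H](c1cc(OCc2ccccc2)cc(OCc2ccccc2)c1)c1c(O)cc(OCc2ccccc2)cc1Br | intermediate
11 | 6-(benzyloxy)-2-[4-(benzyloxy)phenyl]-3-[3,5-bis(benzyloxy)phenyl]-4-bromo-1-benzofuran | Brc1cc(OCc2ccccc2)cc2oc(-c3ccc(OCc4ccccc4)cc3)c(-c3cc(OCc4ccccc4)cc(OCc4ccccc4)c3)c12 | intermediate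
12 | 6-(benzyloxy)-2-[4-(benzyloxy)phenyl]-3-[3,5-bis(benzyloxy)phenyl]-4-ethenyl-1-benzofuran | C=Cc1cc(OCc2ccccc2)cc2oc(-c3ccc(OCc4ccccc4)cc3)c(-c3cc(OCc4ccccc4)cc(OCc4ccccc4)c3)c12 | intermediate
13 | (2S)-2-[4-(benzyloxy)-2-bromo-6-hydroxyphenyl]-1-[4-(benzyloxy)phenyl]-2-[3,5-bis(benzyloxy)phenyl]ethan-1-ol (both C1 epimers) | OC(c1ccc(OCc2ccccc2)cc1)[C@@H](c1cc(OCc2ccccc2)cc(OCc2ccccc2)c1)c1c(O)cc(OCc2ccccc2)cc1Br | intermediate
14 | (2S,3S)-6-(benzyloxy)-2-[4-(benzyloxy)phenyl]-3-[3,5-bis(benzyloxy)phenyl]-4-bromo-2,3-dihydro-1-benzofuran | Brc1cc(OCc2ccccc2)cc2c1[C@H](c1cc(OCc3ccccc3)cc(OCc3ccccc3)c1)[C@@H](c1ccc(OCc3ccccc3)cc1)O2 | intermediate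
15 | 5-bromo-2-hydroxybenzaldehyde | O=Cc1cc(Br)ccc1O | starting material
16 | [(2S,3S)-6-(benzyloxy)-2-[4-(benzyloxy)phenyl]-3-[3,5-bis(benzyloxy)phenyl]-2,3-dihydro-1-benzofuran-4-yl]lithium | [Li]c1cc(OCc2ccccc2)cc2c1[C@H](c1cc(OCc3ccccc3)cc(OCc3ccccc3)c1)[C@@H](c1ccc(OCc3ccccc3)cc1)O2 | intermediate
17 | (5-bromo-2-hydroxyphenyl)[(2S,3S)-6-(benzyloxy)-2-[4-(benzyloxy)phenyl]-3-[3,5-bis(benzyloxy)phenyl]-2,3-dihydro-1-benzofuran-4-yl]methanol (both carbinol epimers) | OC(c1cc(Br)ccc1O)c1cc(OCc2ccccc2)cc2c1[C@H](c1cc(OCc3ccccc3)cc(OCc3ccccc3)c1)[C@@H](c1ccc(OCc3ccccc3)cc1)O2 | intermediate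
18 | 4-bromo-2-{[(2S,3S)-6-(benzyloxy)-2-[4-(benzyloxy)phenyl]-3-[3,5-bis(benzyloxy)phenyl]-2,3-dihydro-1-benzofuran-4-yl](4-methylbenzenesulfonyl)methyl}phenol (both epimers at the sulfonyl carbon) | Cc1ccc(cc1)S(=O)(=O)C(c1cc(Br)ccc1O)c1cc(OCc2ccccc2)cc2c1[C@H](c1cc(OCc3ccccc3)cc(OCc3ccccc3)c1)[C@@H](c1ccc(OCc3ccccc3)cc1)O2 | intermediate
19 | 4-bromo-6-{[(2S,3S)-6-(benzyloxy)-2-[4-(benzyloxy)phenyl]-3-[3,5-bis(benzyloxy)phenyl]-2,3-dihydro-1-benzofuran-4-yl]methylidene}cyclohexa-2,4-dien-1-one | O=C1C=CC(Br)=CC1=Cc1cc(OCc2ccccc2)cc2c1[C@H](c1cc(OCc3ccccc3)cc(OCc3ccccc3)c1)[C@@H](c1ccc(OCc3ccccc3)cc1)O2 | intermediate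
20 | (2R)-2-(5-bromo-2-hydroxyphenyl)-1-[4-(benzyloxy)phenyl]-2-[(2S,3S)-6-(benzyloxy)-2-[4-(benzyloxy)phenyl]-3-[3,5-bis(benzyloxy)phenyl]-2,3-dihydro-1-benzofuran-4-yl]ethan-1-one | O=C(c1ccc(OCc2ccccc2)cc1)[C@@H](c1cc(Br)ccc1O)c1cc(OCc2ccccc2)cc2c1[C@H](c1cc(OCc3ccccc3)cc(OCc3ccccc3)c1)[C@@H](c1ccc(OCc3ccccc3)cc1)O2 | intermediate
21 | (2R)-2-(5-bromo-2-hydroxyphenyl)-1-[4-(benzyloxy)phenyl]-2-[(2S,3S)-6-(benzyloxy)-2-[4-(benzyloxy)phenyl]-3-[3,5-bis(benzyloxy)phenyl]-2,3-dihydro-1-benzofuran-4-yl]ethan-1-ol (both C1 epimers) | OC(c1ccc(OCc2ccccc2)cc1)[C@@H](c1cc(Br)ccc1O)c1cc(OCc2ccccc2)cc2c1[C@H](c1cc(OCc3ccccc3)cc(OCc3ccccc3)c1)[C@@H](c1ccc(OCc3ccccc3)cc1)O2 | intermediate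
22 | (2R,3R)-5-bromo-2-[4-(benzyloxy)phenyl]-3-[(2S,3S)-6-(benzyloxy)-2-[4-(benzyloxy)phenyl]-3-[3,5-bis(benzyloxy)phenyl]-2,3-dihydro-1-benzofuran-4-yl]-2,3-dihydro-1-benzofuran | Brc1ccc2c(c1)[C@@H](c1cc(OCc3ccccc3)cc3c1[C@H](c1cc(OCc4ccccc4)cc(OCc4ccccc4)c1)[C@@H](c1ccc(OCc4ccccc4)cc1)O3)[C@H](c1ccc(OCc3ccccc3)cc1)O2 | intermediate
23 | nonabenzyl ether of 24 (E-stilbene; 2R,3R central and 2S,3S outer dihydrobenzofuran) | c1ccccc1COc1ccc(-c2oc3cc(OCc4ccccc4)cc(/C=C/c4ccc5c(c4)[C@@H](c4cc(OCc6ccccc6)cc6c4[C@H](c4cc(OCc7ccccc7)cc(OCc7ccccc7)c4)[C@@H](c4ccc(OCc7ccccc7)cc4)O6)[C@H](c4ccc(OCc6ccccc6)cc4)O5)c3c2-c2cc(OCc4ccccc4)cc(OCc4ccccc4)c2)cc1 | intermediate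
24 | CNP0135983.1: 5-[(2S,3S)-4-{(2R,3R)-5-[(E)-2-{3-(3,5-dihydroxyphenyl)-6-hydroxy-2-(4-hydroxyphenyl)-1-benzofuran-4-yl}ethenyl]-2-(4-hydroxyphenyl)-2,3-dihydro-1-benzofuran-3-yl}-6-hydroxy-2-(4-hydroxyphenyl)-2,3-dihydro-1-benzofuran-3-yl]benzene-1,3-diol | Oc1ccc(-c2oc3cc(O)cc(/C=C/c4ccc5c(c4)[C@@H](c4cc(O)cc6c4[C@H](c4cc(O)cc(O)c4)[C@@H](c4ccc(O)cc4)O6)[C@H](c4ccc(O)cc4)O5)c3c2-c2cc(O)cc(O)c2)cc1 | target

**Step count**
Total: 12 steps. Longest linear sequence: 10 steps (steps 1, 2, 3, 4, 7, 8, 9, 10, 11, 12); the benzofuran branch (steps 5 and 6) joins at step 11.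

**Three steps most likely to fail, each with a fallback**

Step 4 (enantioselectivity or configurational stability of the triaryl ketone). The fallback sets out from 7 and comes back at 13. Sulfone 7 and aldehyde 8 are combined with an achiral thiazolium catalyst (3-benzyl-5-(2-hydroxyethyl)-4-methylthiazolium chloride, Cs2CO3, CH2Cl2, rt) in the racemic nucleophilic acylation to give the racemic ketone F1, which feeds step 5 unchanged. The stereocentre is then set in the reduction instead of the C–C bond formation: asymmetric transfer hydrogenation under dynamic kinetic resolution (RuCl[(S,S)-TsDPEN](p-cymene), HCO2H/Et3N, DMF, 40 °C; ligand antipode chosen by test run). The amine racemises the acidic α,α-diaryl position while the catalyst reduces one enantiomer faster, giving the (2S)-diol 13, which is cyclised with acid as in step 7.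

Step 9 (the same addition on a hindered, less stabilised quinone methide, with diastereocontrol needed). The fallback sets out from 18 and comes back at 22, skipping 20 and 21. 4-(Benzyloxy)benzyl bromide and dimethyl sulfide give [4-(benzyloxy)benzyl]dimethylsulfonium bromide F2. Its ylide (Cs2CO3, CH2Cl2, 0 °C → rt) adds to quinone methide 19 released from 18, and the phenoxide then displaces dimethyl sulfide in a [4+1] annulation that gives only trans-dihydrobenzofurans. No facial control is expected, so 22 forms together with its (2S,3S)-central-ring diastereomer F3. Because the outer ring is already enantiopure, the two are diastereomers and are separated by chromatography.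

Step 12 (nine ether cleavages beside two acid-labile benzylic ethers and a stilbene). The fallback sets out from 23 and comes back at 24. EtSNa (excess) in DMF at 110 °C cleaves the benzyl ethers by SN2 attack at the benzylic carbon, with no Lewis or Brønsted acid present. The crude polyphenolate is acetylated in the same flask (Ac2O, pyridine) to the nonaacetate F4, which is purified on silica as a stable neutral compound. Deacetylation with K2CO3 (cat.) in MeOH at 0 °C under argon then returns 24.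

**Further compounds**
F1 | step 4 | racemic 2-[4-(benzyloxy)-2-bromo-6-hydroxyphenyl]-1-[4-(benzyloxy)phenyl]-2-[3,5-bis(benzyloxy)phenyl]ethan-1-one | O=C(c1ccc(OCc2ccccc2)cc1)C(c1cc(OCc2ccccc2)cc(OCc2ccccc2)c1)c1c(O)cc(OCc2ccccc2)cc1Br
F2 | step 9 | [4-(benzyloxy)benzyl]dimethylsulfonium bromide | C[S+](C)Cc1ccc(OCc2ccccc2)cc1.[Br-]
F3 | step 9 | (2S,3S)-5-bromo-2-[4-(benzyloxy)phenyl]-3-[(2S,3S)-6-(benzyloxy)-2-[4-(benzyloxy)phenyl]-3-[3,5-bis(benzyloxy)phenyl]-2,3-dihydro-1-benzofuran-4-yl]-2,3-dihydro-1-benzofuran | Brc1ccc2c(c1)[C@H](c1cc(OCc3ccccc3)cc3c1[C@H](c1cc(OCc4ccccc4)cc(OCc4ccccc4)c1)[C@@H](c1ccc(OCc4ccccc4)cc1)O3)[C@@H](c1ccc(OCc3ccccc3)cc1)O2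
F4 | step 12 | nonaacetate of 24 | CC(=O)Oc1ccc(-c2oc3cc(OC(C)=O)cc(/C=C/c4ccc5c(c4)[C@@H](c4cc(OC(C)=O)cc6c4[C@H](c4cc(OC(C)=O)cc(OC(C)=O)c4)[C@@H](c4ccc(OC(C)=O)cc4)O6)[C@H](c4ccc(OC(C)=O)cc4)O5)c3c2-c2cc(OC(C)=O)cc(OC(C)=O)c2)cc1
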